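E, the other product, stands in no reading of the runs so far; Z and X do, and they tell you how much J has gone if you count E as nil, which is my assumption here.

| setting | red | ochre | grey | flask |
|---|---|---|---|---|
| J | 0.050 M (fed, over 10 h) | 0.050 M (fed, over 10 h) | 0.075 M (fed, over 10 h) | 0.050 M (fed, over 10 h) |
| Q | 0.050 M | 0.075 M | 0.10 M | 0.100 M |
| remark | run made earlier; the fed solution adds 0.50 times the starting volume | run made earlier; the fed solution adds 0.50 times the starting volume | run made earlier; the fed solution adds 0.50 times the starting volume | the fed solution adds 0.50 times the starting volume |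
| time |  |  |  | 20 h |

| run | time / h | X / % | Z / % |
|---|---|---|---|
| red | 3.00 | 0.7 | 2.9 |
| red | 6.00 | 0 | 6.5 |
| red | 10.0 | 0.4 | 14.1 |
| red | 15.0 | 1.0 | 21.9 |
| red | 20.0 | 0 | 28.9 |
| red | 25.0 | 2.2 | 33.6 |
| ochre | 1.33 | 0 | 0.3 |
| ochre | 4.00 | 0.3 | 4.8 |
| ochre | 6.00 | 0 | 9.4 |
| ochre | 10.0 | 0.4 | 20.6 |
| ochre | 15.0 | 2.0 | 30.3 |
| ochre | 20.0 | 2.7 | 38.6 |
| ochre | 25.0 | 3.4 | 45.0 |
| grey | 2.00 | 1.1 | 0.6 |
| grey | 4.00 | 0.4 | 7.1 |
| grey | 6.00 | 0.1 | 11.9 |
| grey | 12.0 | 2.6 | 28.1 |
| grey | 25.0 | 3.8 | 46.0 |

(each reading ± 1 percentage point)

- which holds at 20 h: what has brought the reaction to rest, or that it has not come to rest (Q has run out first / forward and back rates have come level / it is still moving / all of J has reacted)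
- amount of X at 20 h, in percent of the J charged
- amount of Z at 20 h, in percent of the J charged
- amount of E at 20 h, in percent of the J charged

- charges are per starting volume, the dose included; the dosed solution carries all of it
- the reaction counts as stopped when no species that holds the J changes by six tenths of a point or more over the second half of the time
- percentages count the whole charge, also what has not yet gone in

Take the red run after its feed has ended. J stands at 85.5% at 10.0 h and 64.2% at 25.0 h. J reacts at a rate k·cJ·cQ, so at any moment its time constant is one over k·cQ. In red, Q is charged equal to J and falls along with it, so this is no pseudo-first-order decay; what I read is an average time constant over the tail, and as a rough rule I scale it as one over the Q charge. Read as one average decay, red gives 52.4 h. Ochre has 1.50 times the Q, so it should give 34.9 h, and it reads 35.2 h. Grey, with more J, reads 40.3 h, longer than the 26.2 h the scaling gives, so I keep the rule to the J charge of red and ochre, which this flask shares.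

For this flask the scaling gives 26.2 h: call it the tail time, the time constant of the fall of J after the feed.

Now solve both ends and join. The feed of 10 h is shorter than the tail time, so I let the loss during the feed grow with the Q charge: red's 14.5% becomes 29.0%, leaving J at 71.0%. One decay over the remaining time then gives 48.5% at 20 h. That is a fall of 22 percentage points over the second half, so by my reckoning the flask is still moving. The readings hold no E, so I have no reckoning for it.

The forecast says it is still moving, with X 4% (2.5% to 6%), Z 46% (41% to 51%) and E 54% (48% to 60%). Its ground is: “The pattern fits J + Q ⇌ Z + E, followed by a slow Z + Q → X + E.”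

The flask is it is still moving, with X 4.59%, Z 44.4% and E 3.57%, against the forecast's 54% of E. It also holds a species no run reported, the leaving ligand L, at 0.0202 M.

    X → E (k = 0.0966 h⁻¹)
    J + Q ⇌ L + Z (K = 4.20, k = 0.913 M⁻¹ h⁻¹)
    Z + Q ⇌ L + X (K = 1.20, k = 0.339 M⁻¹ h⁻¹)

J stands at 47.5% against my 48.5%. Put the tail time of 26.2 h on a neighbour flask charged with 0.020 M of J and the same Q, and it again gives 48.5% of J; that flask holds 42.7%.

The readings stem from a simulated flask on assumed constants, noise included.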